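**Retrosynthetic overview**
1. The central C6'–C6'' biaryl bond is cut last (Suzuki–Miyaura coupling of two naphthyl-isoquinoline halves that each carry a chlorine at that carbon); all phenols are masked as isopropyl ethers and freed at the end with BCl3.
2. Left half: the dihydroisoquinoline ring is closed on biaryl carbinol 19 by one annulation with acetonitrile that forms N–C3 and C1–C8a together; C1, its methyl group and N are an intact acetonitrile unit.
3. Enabling feature: C8a of the benzene ring of the dihydroisoquinoline is ortho to the C8 methoxy oxygen and para to the C6 oxygen, and it lies 1,4 to C3 (C8a–C4a–C4–C3), so a nitrilium carbon held on N at C3 reaches this most nucleophilic ring carbon in a six-membered closure.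
4. Right half: tetrahydroisoquinoline from a cyclic sulfamidate (C3), bromination, Bischler–Napieralski closure and trans-selective reduction (C1), then Suzuki–Miyaura coupling at C5.
5. Ring order: naphthalene 11 (Stobbe condensation and ring closure, used twice), then the tetrahydroisoquinoline, then the two naphthyl–aryl bonds, then the dihydroisoquinoline (key step), then the central bond.

Key step: step 11

Remark: the SMILES fixes three stereocentres (C3 of the dihydroisoquinoline, C1 and C3 of the tetrahydroisoquinoline, all R) and no axial configuration, so the hindered biaryl axes are treated as unspecified; 19, 23 and 36 to 39 are carried as atropisomer mixtures, to be separated by HPLC at 39 if a single atropisomer is wanted.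

**Route**

Step 1
Reactants: 1 4-chloro-3-hydroxybenzaldehyde
Product: 2 2-bromo-4-chloro-5-hydroxybenzaldehyde
Conditions: Br2, AcOH, rt
Reagents that add atoms: bromine BrBr
Why: Electrophilic aromatic bromination is directed para to the phenolic OH (one ortho position is blocked by Cl and the other is flanked by CHO), as in the known bromination of 3-hydroxybenzaldehyde.

Step 2
Reactants: 2 2-bromo-4-chloro-5-hydroxybenzaldehyde
Product: 3 2-bromo-4-chloro-5-(propan-2-yloxy)benzaldehyde
Conditions: 2-bromopropane, K2CO3, DMF, 60 °C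
Reagents that add atoms: 2-bromopropane CC(C)Br
Why: Williamson ether synthesis gives the isopropyl ether, a phenol protecting group that tolerates the bases, hydrides and organometallics used later and is cleaved at the end by BCl3.

Step 3
Reactants: 3 2-bromo-4-chloro-5-(propan-2-yloxy)benzaldehyde; 4 diethyl succinate
Product: 5 (3E)-4-[2-bromo-4-chloro-5-(propan-2-yloxy)phenyl]-3-(ethoxycarbonyl)but-3-enoic acid
Conditions: KOtBu, t-BuOH, reflux; then aq HCl
Reagents that add atoms: none
Why: The Stobbe condensation proceeds through the paraconic lactone and its ring opening to the (E)-half-ester, which places the CH2CO2H arm cis to the aryl ring as the ring closure requires.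

Step 4
Reactants: 5 (3E)-4-[2-bromo-4-chloro-5-(propan-2-yloxy)phenyl]-3-(ethoxycarbonyl)but-3-enoic acid
Product: 6 ethyl 4-acetoxy-8-bromo-6-chloro-5-(propan-2-yloxy)naphthalene-2-carboxylate
Conditions: Ac2O, NaOAc, 140 °C
Reagents that add atoms: acetic anhydride CC(=O)OC(C)=O
Why: Intramolecular Friedel–Crafts acylation through the mixed anhydride can take place only at the single free ortho carbon (ortho to the isopropoxy group), and the naphthol formed is trapped as its acetate, the classical Stobbe naphthalene synthesis.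

Step 5
Reactants: 6 ethyl 4-acetoxy-8-bromo-6-chloro-5-(propan-2-yloxy)naphthalene-2-carboxylate
Product: 8 ethyl 8-bromo-6-chloro-4-methoxy-5-(propan-2-yloxy)naphthalene-2-carboxylate, via naphthol 7 (not isolated)
Conditions: K2CO3, EtOH, rt; then MeI, K2CO3, DMF, 50 °C
Reagents that add atoms: iodomethane CI
Why: Base-mediated ethanolysis of the aryl acetate followed by Williamson methylation of the freed peri-naphthol installs the 4-methoxy group, and ethanol as the solvent keeps the ethyl ester unchanged.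

Step 6
Reactants: 8 ethyl 8-bromo-6-chloro-4-methoxy-5-(propan-2-yloxy)naphthalene-2-carboxylate
Product: 9 [8-bromo-6-chloro-4-methoxy-5-(propan-2-yloxy)naphthalen-2-yl]methanol
Conditions: iBu2AlH, CH2Cl2, −78 to 0 °C
Reagents that add atoms: none
Why: Hydride reduction of the ester with iBu2AlH gives the primary alcohol and leaves both aryl halides untouched.

Step 7
Reactants: 9 [8-bromo-6-chloro-4-methoxy-5-(propan-2-yloxy)naphthalen-2-yl]methanol
Product: 11 4-bromo-2-chloro-8-methoxy-6-methyl-1-(propan-2-yloxy)naphthalene, via mesylate 10 (not isolated)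
Conditions: MsCl, Et3N, CH2Cl2, 0 °C; crude mesylate in THF, LiBHEt3, 0 °C to rt
Reagents that add atoms: none
Why: Sulfonylation and SN2 hydride displacement of the benzylic sulfonate with LiBHEt3 convert CH2OH into CH3 without attack on the aryl bromide or chloride.

Step 8
Reactants: 12 3-bromo-5-methoxyphenol
Product: 13 1-bromo-3-methoxy-5-(propan-2-yloxy)benzene
Conditions: 2-bromopropane, K2CO3, DMF, 60 °C
Reagents that add atoms: 2-bromopropane CC(C)Br
Why: Williamson ether synthesis differentiates the two oxygens of the future dihydroisoquinoline ring as a methyl ether that stays and an isopropyl ether that is removed at the end.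

Step 9
Reactants: 13 1-bromo-3-methoxy-5-(propan-2-yloxy)benzene; 14 (S)-2-methyloxirane ((S)-propylene oxide)
Product: 16 (2S)-1-[3-methoxy-5-(propan-2-yloxy)phenyl]propan-2-ol, via Grignard reagent 15 (not isolated)
Conditions: Mg, THF, reflux; then CuI (10 mol %), 14, −30 to 0 °C; H2O
Reagents that add atoms: none
Why: Copper-catalysed SN2 opening of the epoxide by the aryl Grignard reagent at its unsubstituted carbon leaves the stereocentre of (S)-propylene oxide untouched and so gives the (S)-carbinol.

Step 10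
Reactants: 16 (2S)-1-[3-methoxy-5-(propan-2-yloxy)phenyl]propan-2-ol; 11 4-bromo-2-chloro-8-methoxy-6-methyl-1-(propan-2-yloxy)naphthalene
Product: 19 (2S)-1-{4-[3-chloro-5-methoxy-7-methyl-4-(propan-2-yloxy)naphthalen-1-yl]-3-methoxy-5-(propan-2-yloxy)phenyl}propan-2-ol, via aryllithium 17 (not isolated), via arylzinc chloride 18 (not isolated)
Conditions: n-BuLi (2.3 equiv), TMEDA, THF, 0 °C to rt; ZnCl2, 0 °C; then 11 (1.1 equiv), Pd(OAc)2, RuPhos, THF/NMP, 65 °C
Reagents that add atoms: none
Why: Directed ortho-metalation takes place at the carbon between the two alkoxy groups (the most acidic position of a 1,3-dialkoxybenzene), and after transmetalation the Negishi coupling engages the C–Br bond, which adds to zerovalent palladium far faster than the C–Cl bond when the bromide is kept in slight excess.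

Step 11
Reactants: 19 (2S)-1-{4-[3-chloro-5-methoxy-7-methyl-4-(propan-2-yloxy)naphthalen-1-yl]-3-methoxy-5-(propan-2-yloxy)phenyl}propan-2-ol; 20 acetonitrile
Product: 23 (3R)-7-[3-chloro-5-methoxy-7-methyl-4-(propan-2-yloxy)naphthalen-1-yl]-8-methoxy-1,3-dimethyl-6-(propan-2-yloxy)-3,4-dihydroisoquinoline, via triflate 21 (not isolated), via nitrilium triflate 22 (not isolated)
Conditions: Tf2O (1.1 equiv), 2,6-di-tert-butyl-4-methylpyridine, MeCN/CH2Cl2 (1:1), −40 °C to rt; aq NaHCO3
Reagents that add atoms: none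
Why: Proposed new method: Tf2O turns the (S)-carbinol into secondary triflate 21, the nitrogen of acetonitrile displaces the triflate in an SN2 step (Ritter-type N-alkylation) to give N-alkylnitrilium ion 22, and the nitrilium carbon is then attacked by ring carbon C8a with loss of a proton, which gives the 1-methyl-3,4-dihydroisoquinoline with both new bonds (N–C3 and C1–C8a) made in one flask. The closest known reaction types are the Tf2O-promoted annulation of 2-arylethanols with nitriles to 3,4-dihydroisoquinolines and the Bischler–Napieralski closure of nitrilium ions (used in step 16); new here is the use of an enantiopure secondary carbinol with the demand for clean inversion. The heterocycle closes by a 6-endo-dig electrophilic aromatic substitution that follows the intermolecular N–C3 bond formation. C3 is set as (R) by inversion of the (S)-carbinol derived from (S)-propylene oxide: the unstabilised secondary triflate should not ionise at low temperature, and aryl participation should be weak because the ipso carbon is meta to both oxygens and the twisted naphthyl group cannot donate. The step needs regioselectivity between the two free ortho carbons and substitution in preference to elimination: the naphthyl group holds both alkoxy groups turned toward the flanking ring CH positions, so the isopropoxy group shields its ortho carbon while the carbon beside the small methoxy group (para to the better donor) reacts, and a non-nucleophilic hindered pyridine base in acetonitrile as cosolvent should favour nitrile capture over E2.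

Step 12
Reactants: 24 5-bromobenzene-1,3-diol
Product: 25 1-bromo-3,5-bis(propan-2-yloxy)benzene
Conditions: 2-bromopropane, K2CO3, DMF, 70 °C
Reagents that add atoms: 2-bromopropane CC(C)Br
Why: Double Williamson ether synthesis protects both phenols as isopropyl ethers.

Step 13
Reactants: 25 1-bromo-3,5-bis(propan-2-yloxy)benzene; 26 tert-butyl (4R)-4-methyl-1,2,3-oxathiazolidine-3-carboxylate 2,2-dioxide
Product: 29 tert-butyl N-{(2R)-1-[3,5-bis(propan-2-yloxy)phenyl]propan-2-yl}carbamate, via Grignard reagent 27 (not isolated), via N-sulfamate salt 28 (not isolated)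
Conditions: Mg, THF, reflux; then CuI (10 mol %), 26, −20 °C to rt; then 10% aq citric acid, rt
Reagents that add atoms: none
Why: Copper-catalysed SN2 opening of the cyclic sulfamidate at its CH2–O carbon, a known route to N-Boc amphetamines, followed by mild acid hydrolysis of the N-sulfamate carries the (R)-centre of the reagent unchanged into the product.

Step 14
Reactants: 29 tert-butyl N-{(2R)-1-[3,5-bis(propan-2-yloxy)phenyl]propan-2-yl}carbamate
Product: 31 N-{(2R)-1-[3,5-bis(propan-2-yloxy)phenyl]propan-2-yl}acetamide, via ammonium chloride 30 (not isolated)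
Conditions: HCl, dioxane, rt; then Ac2O, Et3N, CH2Cl2, 0 °C
Reagents that add atoms: acetic anhydride CC(=O)OC(C)=O
Why: Acidolysis of the Boc group and N-acetylation of the liberated amine give the Bischler–Napieralski substrate without touching the stereocentre or the isopropyl ethers.

Step 15
Reactants: 31 N-{(2R)-1-[3,5-bis(propan-2-yloxy)phenyl]propan-2-yl}acetamide
Product: 32 N-{(2R)-1-[2-bromo-3,5-bis(propan-2-yloxy)phenyl]propan-2-yl}acetamide
Conditions: NBS (1.0 equiv), MeCN, 0 °C
Reagents that add atoms: N-bromosuccinimide O=C1CCC(=O)N1Br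
Why: Electrophilic aromatic bromination of the 5-alkylresorcinol diether occurs at a carbon ortho to the side chain and para to an isopropoxy group and not between the two bulky isopropoxy groups, and the two such carbons are equivalent by symmetry.

Step 16
Reactants: 32 N-{(2R)-1-[2-bromo-3,5-bis(propan-2-yloxy)phenyl]propan-2-yl}acetamide
Product: 33 (3R)-5-bromo-1,3-dimethyl-6,8-bis(propan-2-yloxy)-3,4-dihydroisoquinoline
Conditions: Tf2O, 2-chloropyridine, CH2Cl2, −78 °C to rt
Reagents that add atoms: none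
Why: Bischler–Napieralski cyclisation through the nitrilium ion formed by amide activation closes onto the only free ortho carbon, which is ortho and para to the two isopropoxy groups, so that bromine ends up at C5.

Step 17
Reactants: 33 (3R)-5-bromo-1,3-dimethyl-6,8-bis(propan-2-yloxy)-3,4-dihydroisoquinoline
Product: 34 (1R,3R)-5-bromo-1,3-dimethyl-6,8-bis(propan-2-yloxy)-1,2,3,4-tetrahydroisoquinoline
Conditions: LiAlH4, AlMe3, THF, −78 °C
Reagents that add atoms: none
Why: In this known trans-selective reduction of 1,3-dimethyl-3,4-dihydroisoquinolines the N-bound aluminium Lewis acid forces the C3 methyl group pseudoaxial and hydride addition sets C1 as (R) trans to the C3 methyl group, while the low temperature spares the aryl bromide.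

Step 18
Reactants: 11 4-bromo-2-chloro-8-methoxy-6-methyl-1-(propan-2-yloxy)naphthalene
Product: 35 2-[3-chloro-5-methoxy-7-methyl-4-(propan-2-yloxy)naphthalen-1-yl]-4,4,5,5-tetramethyl-1,3,2-dioxaborolane
Conditions: B2pin2, KOAc, PdCl2(dppf), dioxane, 85 °C
Reagents that add atoms: bis(pinacolato)diboron CC1(C)OB(OC1(C)C)B1OC(C)(C)C(C)(C)O1
Why: Miyaura borylation with PdCl2(dppf) is selective for the C–Br bond, since this catalyst does not insert into the electron-rich aryl chloride.

Step 19
Reactants: 35 2-[3-chloro-5-methoxy-7-methyl-4-(propan-2-yloxy)naphthalen-1-yl]-4,4,5,5-tetramethyl-1,3,2-dioxaborolane; 34 (1R,3R)-5-bromo-1,3-dimethyl-6,8-bis(propan-2-yloxy)-1,2,3,4-tetrahydroisoquinoline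
Product: 36 (1R,3R)-5-[3-chloro-5-methoxy-7-methyl-4-(propan-2-yloxy)naphthalen-1-yl]-1,3-dimethyl-6,8-bis(propan-2-yloxy)-1,2,3,4-tetrahydroisoquinoline
Conditions: Pd(PPh3)4 (10 mol %), Ba(OH)2, DME/H2O, 85 °C
Reagents that add atoms: none
Why: Suzuki–Miyaura coupling with Pd(PPh3)4 and Ba(OH)2 forms the hindered biaryl bond, a catalyst system that leaves the aryl chloride untouched, and the doubly alpha-branched secondary amine is too hindered for N-arylation.

Step 20
Reactants: 23 (3R)-7-[3-chloro-5-methoxy-7-methyl-4-(propan-2-yloxy)naphthalen-1-yl]-8-methoxy-1,3-dimethyl-6-(propan-2-yloxy)-3,4-dihydroisoquinoline; 36 (1R,3R)-5-[3-chloro-5-methoxy-7-methyl-4-(propan-2-yloxy)naphthalen-1-yl]-1,3-dimethyl-6,8-bis(propan-2-yloxy)-1,2,3,4-tetrahydroisoquinoline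
Product: 38 penta-O-isopropyl korundamine A (isopropyl ethers at O6 of the dihydroisoquinoline; at O6 and O8 of the tetrahydroisoquinoline; at O5 of both naphthalenes), via boronate 37 (not isolated)
Conditions: 23, B2pin2, KOAc, Pd(OAc)2, XPhos, dioxane, 100 °C; then 36, aq K3PO4, 90 °C
Reagents that add atoms: none
Why: One-pot Miyaura borylation and Suzuki–Miyaura coupling of the two aryl chlorides with the Pd(OAc)2/XPhos catalyst forms the central biaryl bond, which carries only one ortho substituent on each side and is therefore the least hindered of the three axes.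

Step 21
Reactants: 38 penta-O-isopropyl korundamine A
Product: 39 korundamine A
Conditions: BCl3, CH2Cl2, −20 °C to rt; then MeOH/H2O
Reagents that add atoms: none
Why: Lewis-acid ether cleavage with BCl3 removes isopropyl aryl ethers through loss of the secondary alkyl group much faster than methyl ethers, so that the five phenols are freed while the three methoxy groups, the imine and the three stereocentres stay untouched.

**Compound list**
1 | 4-chloro-3-hydroxybenzaldehyde | O=Cc1ccc(Cl)c(O)c1 | starting material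
2 | 2-bromo-4-chloro-5-hydroxybenzaldehyde | O=Cc1cc(O)c(Cl)cc1Br | intermediate
3 | 2-bromo-4-chloro-5-(propan-2-yloxy)benzaldehyde | O=Cc1cc(OC(C)C)c(Cl)cc1Br | intermediate
4 | diethyl succinate | CCOC(=O)CCC(=O)OCC | starting material
5 | (3E)-4-[2-bromo-4-chloro-5-(propan-2-yloxy)phenyl]-3-(ethoxycarbonyl)but-3-enoic acid | OC(=O)C/C(=C\c1cc(OC(C)C)c(Cl)cc1Br)C(=O)OCC | intermediate
6 | ethyl 4-acetoxy-8-bromo-6-chloro-5-(propan-2-yloxy)naphthalene-2-carboxylate | CCOC(=O)c1cc(OC(C)=O)c2c(OC(C)C)c(Cl)cc(Br)c2c1 | intermediate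
7 | ethyl 8-bromo-6-chloro-4-hydroxy-5-(propan-2-yloxy)naphthalene-2-carboxylate | CCOC(=O)c1cc(O)c2c(OC(C)C)c(Cl)cc(Br)c2c1 | intermediate
8 | ethyl 8-bromo-6-chloro-4-methoxy-5-(propan-2-yloxy)naphthalene-2-carboxylate | CCOC(=O)c1cc(OC)c2c(OC(C)C)c(Cl)cc(Br)c2c1 | intermediate
9 | [8-bromo-6-chloro-4-methoxy-5-(propan-2-yloxy)naphthalen-2-yl]methanol | OCc1cc(OC)c2c(OC(C)C)c(Cl)cc(Br)c2c1 | intermediate
10 | [8-bromo-6-chloro-4-methoxy-5-(propan-2-yloxy)naphthalen-2-yl]methyl methanesulfonate | CS(=O)(=O)OCc1cc(OC)c2c(OC(C)C)c(Cl)cc(Br)c2c1 | intermediate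
11 | 4-bromo-2-chloro-8-methoxy-6-methyl-1-(propan-2-yloxy)naphthalene | Cc1cc(OC)c2c(OC(C)C)c(Cl)cc(Br)c2c1 | intermediate
12 | 3-bromo-5-methoxyphenol | COc1cc(O)cc(Br)c1 | starting material
13 | 1-bromo-3-methoxy-5-(propan-2-yloxy)benzene | COc1cc(Br)cc(OC(C)C)c1 | intermediate
14 | (S)-2-methyloxirane | C[C@H]1CO1 | starting material
15 | [3-methoxy-5-(propan-2-yloxy)phenyl]magnesium bromide | COc1cc([Mg]Br)cc(OC(C)C)c1 | intermediate
16 | (2S)-1-[3-methoxy-5-(propan-2-yloxy)phenyl]propan-2-ol | C[C@H](O)Cc1cc(OC)cc(OC(C)C)c1 | intermediate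
17 | lithium (2S)-1-[4-lithio-3-methoxy-5-(propan-2-yloxy)phenyl]propan-2-olate | C[C@H]([O-])Cc1cc(OC)c([Li])c(OC(C)C)c1.[Li+] | intermediate
18 | lithium (2S)-1-[4-(chlorozincio)-3-methoxy-5-(propan-2-yloxy)phenyl]propan-2-olate | C[C@H]([O-])Cc1cc(OC)c([Zn]Cl)c(OC(C)C)c1.[Li+] | intermediate
19 | (2S)-1-{4-[3-chloro-5-methoxy-7-methyl-4-(propan-2-yloxy)naphthalen-1-yl]-3-methoxy-5-(propan-2-yloxy)phenyl}propan-2-ol | C[C@H](O)Cc1cc(OC)c(-c2cc(Cl)c(OC(C)C)c3c(OC)cc(C)cc23)c(OC(C)C)c1 | intermediate
20 | acetonitrile | CC#N | starting material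
21 | (2S)-1-{4-[3-chloro-5-methoxy-7-methyl-4-(propan-2-yloxy)naphthalen-1-yl]-3-methoxy-5-(propan-2-yloxy)phenyl}propan-2-yl trifluoromethanesulfonate | C[C@H](OS(=O)(=O)C(F)(F)F)Cc1cc(OC)c(-c2cc(Cl)c(OC(C)C)c3c(OC)cc(C)cc23)c(OC(C)C)c1 | intermediate
22 | N-[(2R)-1-{4-[3-chloro-5-methoxy-7-methyl-4-(propan-2-yloxy)naphthalen-1-yl]-3-methoxy-5-(propan-2-yloxy)phenyl}propan-2-yl]acetonitrilium trifluoromethanesulfonate | C[C@H](Cc1cc(OC)c(-c2cc(Cl)c(OC(C)C)c3c(OC)cc(C)cc23)c(OC(C)C)c1)[N+]#CC.[O-]S(=O)(=O)C(F)(F)F | intermediate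
23 | (3R)-7-[3-chloro-5-methoxy-7-methyl-4-(propan-2-yloxy)naphthalen-1-yl]-8-methoxy-1,3-dimethyl-6-(propan-2-yloxy)-3,4-dihydroisoquinoline | COc1c2c(cc(OC(C)C)c1-c1cc(Cl)c(OC(C)C)c3c(OC)cc(C)cc13)C[C@@H](C)N=C2C | intermediate
24 | 5-bromobenzene-1,3-diol | Oc1cc(O)cc(Br)c1 | starting material
25 | 1-bromo-3,5-bis(propan-2-yloxy)benzene | CC(C)Oc1cc(Br)cc(OC(C)C)c1 | intermediate
26 | tert-butyl (4R)-4-methyl-1,2,3-oxathiazolidine-3-carboxylate 2,2-dioxide | C[C@@H]1COS(=O)(=O)N1C(=O)OC(C)(C)C | starting material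
27 | [3,5-bis(propan-2-yloxy)phenyl]magnesium bromide | CC(C)Oc1cc([Mg]Br)cc(OC(C)C)c1 | intermediate
28 | bromomagnesium N-(tert-butoxycarbonyl)-N-{(2R)-1-[3,5-bis(propan-2-yloxy)phenyl]propan-2-yl}sulfamate | CC(C)Oc1cc(C[C@@H](C)N(C(=O)OC(C)(C)C)S(=O)(=O)[O-])cc(OC(C)C)c1.[Mg+]Br | intermediate
29 | tert-butyl N-{(2R)-1-[3,5-bis(propan-2-yloxy)phenyl]propan-2-yl}carbamate | CC(C)Oc1cc(C[C@@H](C)NC(=O)OC(C)(C)C)cc(OC(C)C)c1 | intermediate
30 | (2R)-1-[3,5-bis(propan-2-yloxy)phenyl]propan-2-aminium chloride | CC(C)Oc1cc(C[C@@H](C)[NH3+])cc(OC(C)C)c1.[Cl-] | intermediate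
31 | N-{(2R)-1-[3,5-bis(propan-2-yloxy)phenyl]propan-2-yl}acetamide | CC(C)Oc1cc(C[C@@H](C)NC(C)=O)cc(OC(C)C)c1 | intermediate
32 | N-{(2R)-1-[2-bromo-3,5-bis(propan-2-yloxy)phenyl]propan-2-yl}acetamide | CC(C)Oc1cc(OC(C)C)c(Br)c(C[C@@H](C)NC(C)=O)c1 | intermediate
33 | (3R)-5-bromo-1,3-dimethyl-6,8-bis(propan-2-yloxy)-3,4-dihydroisoquinoline | CC(C)Oc1cc(OC(C)C)c2c(c1Br)C[C@@H](C)N=C2C | intermediate
34 | (1R,3R)-5-bromo-1,3-dimethyl-6,8-bis(propan-2-yloxy)-1,2,3,4-tetrahydroisoquinoline | CC(C)Oc1cc(OC(C)C)c2c(c1Br)C[C@@H](C)N[C@@H]2C | intermediate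
35 | 2-[3-chloro-5-methoxy-7-methyl-4-(propan-2-yloxy)naphthalen-1-yl]-4,4,5,5-tetramethyl-1,3,2-dioxaborolane | Cc1cc(OC)c2c(OC(C)C)c(Cl)cc(B3OC(C)(C)C(C)(C)O3)c2c1 | intermediate
36 | (1R,3R)-5-[3-chloro-5-methoxy-7-methyl-4-(propan-2-yloxy)naphthalen-1-yl]-1,3-dimethyl-6,8-bis(propan-2-yloxy)-1,2,3,4-tetrahydroisoquinoline | Cc1cc(OC)c2c(OC(C)C)c(Cl)cc(-c3c(OC(C)C)cc(OC(C)C)c4c3C[C@@H](C)N[C@@H]4C)c2c1 | intermediate
37 | (3R)-8-methoxy-7-[5-methoxy-7-methyl-4-(propan-2-yloxy)-3-(4,4,5,5-tetramethyl-1,3,2-dioxaborolan-2-yl)naphthalen-1-yl]-1,3-dimethyl-6-(propan-2-yloxy)-3,4-dihydroisoquinoline | COc1c2c(cc(OC(C)C)c1-c1cc(B3OC(C)(C)C(C)(C)O3)c(OC(C)C)c3c(OC)cc(C)cc13)C[C@@H](C)N=C2C | intermediate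
38 | penta-O-isopropyl korundamine A | COc1c2c(cc(OC(C)C)c1-c1cc(-c3cc(-c4c(OC(C)C)cc(OC(C)C)c5c4C[C@@H](C)N[C@@H]5C)c4cc(C)cc(OC)c4c3OC(C)C)c(OC(C)C)c3c(OC)cc(C)cc13)C[C@@H](C)N=C2C | intermediate
39 | korundamine A | COc1c2c(cc(O)c1-c1cc(-c3cc(-c4c(O)cc(O)c5c4C[C@@H](C)N[C@@H]5C)c4cc(C)cc(OC)c4c3O)c(O)c3c(OC)cc(C)cc13)C[C@@H](C)N=C2C | target

**Step count and risks**

Total step count: 21. Longest linear sequence: 11 steps (steps 1 to 7, 10, 11, 20, 21; the sequence through steps 18 and 19 is equally long).

Steps most likely to fail: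

1. Step 11 (key annulation). What may go wrong: erosion of the C3 configuration if an aryl-assisted or ionising pathway competes with direct displacement; elimination of the triflate to the propenylarene; ring closure at the carbon beside the isopropoxy group. Fallback with known chemistry, setting out from 19 and returning at 23: Mitsunobu azidation of 19 (PPh3, DIAD, diphenylphosphoryl azide, THF, 0 °C to rt) should give with inversion the (R)-azide F1; Staudinger reduction (PPh3, THF/H2O, 50 °C) should give the (R)-amine F2; acetylation (Ac2O, Et3N, CH2Cl2) should give the acetamide F3; Bischler–Napieralski cyclisation of F3 (Tf2O, 2-chloropyridine, CH2Cl2, −78 °C to rt, as in step 16) closes the ring to 23, any regioisomer being removed by chromatography.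

2. Step 10 (metalation and Negishi coupling). What may go wrong: metalation at a ring carbon flanking the side chain or incomplete metalation of the alkoxide; slow coupling at the doubly ortho-substituted zinc centre; insertion of palladium into the C–Cl bond with oligomer formation. Fallback, setting out from 16 and returning at 19: lithiation as in step 10 and quenching with I2 (THF, −78 °C) should give the aryl iodide F4, which can be purified and its substitution pattern confirmed; Suzuki–Miyaura coupling of F4 with boronate 35 (Pd(PPh3)4, Ba(OH)2, DME/H2O, 85 °C, a catalyst inert to the aryl chloride) then gives 19.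

3. Step 20 (one-pot borylation and central coupling). What may go wrong: protodeboronation or homocoupling of boronate 37 before the cross-coupling; inhibition of the catalyst by the free amine and the imine. Fallback, setting out from 36 and returning at 39, with the amine masked, the roles of the partners reversed and the boronate isolated: Boc2O (neat, 70 °C) should give the carbamate F5; Miyaura borylation (B2pin2, KOAc, Pd(OAc)2, XPhos, dioxane, 100 °C) should give the isolated boronate F6; Suzuki–Miyaura coupling of F6 with chloride 23 (Pd(OAc)2, SPhos, K3PO4, toluene/H2O, 90 °C) should give the N-Boc protected dimer F7; BCl3 (CH2Cl2, −20 °C to rt) then removes the Boc group together with the five isopropyl groups and gives 39.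

Further compounds
F1 | step 11 | (2R)-2-azido-1-{4-[3-chloro-5-methoxy-7-methyl-4-(propan-2-yloxy)naphthalen-1-yl]-3-methoxy-5-(propan-2-yloxy)phenyl}propane | C[C@@H](N=[N+]=[N-])Cc1cc(OC)c(-c2cc(Cl)c(OC(C)C)c3c(OC)cc(C)cc23)c(OC(C)C)c1
F2 | step 11 | (2R)-1-{4-[3-chloro-5-methoxy-7-methyl-4-(propan-2-yloxy)naphthalen-1-yl]-3-methoxy-5-(propan-2-yloxy)phenyl}propan-2-amine | C[C@@H](N)Cc1cc(OC)c(-c2cc(Cl)c(OC(C)C)c3c(OC)cc(C)cc23)c(OC(C)C)c1
F3 | step 11 | N-[(2R)-1-{4-[3-chloro-5-methoxy-7-methyl-4-(propan-2-yloxy)naphthalen-1-yl]-3-methoxy-5-(propan-2-yloxy)phenyl}propan-2-yl]acetamide | C[C@@H](NC(C)=O)Cc1cc(OC)c(-c2cc(Cl)c(OC(C)C)c3c(OC)cc(C)cc23)c(OC(C)C)c1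
F4 | step 10 | (2S)-1-[4-iodo-3-methoxy-5-(propan-2-yloxy)phenyl]propan-2-ol | C[C@H](O)Cc1cc(OC)c(I)c(OC(C)C)c1
F5 | step 20 | tert-butyl (1R,3R)-5-[3-chloro-5-methoxy-7-methyl-4-(propan-2-yloxy)naphthalen-1-yl]-1,3-dimethyl-6,8-bis(propan-2-yloxy)-3,4-dihydroisoquinoline-2(1H)-carboxylate | Cc1cc(OC)c2c(OC(C)C)c(Cl)cc(-c3c(OC(C)C)cc(OC(C)C)c4c3C[C@@H](C)N(C(=O)OC(C)(C)C)[C@@H]4C)c2c1
F6 | step 20 | tert-butyl (1R,3R)-5-[5-methoxy-7-methyl-4-(propan-2-yloxy)-3-(4,4,5,5-tetramethyl-1,3,2-dioxaborolan-2-yl)naphthalen-1-yl]-1,3-dimethyl-6,8-bis(propan-2-yloxy)-3,4-dihydroisoquinoline-2(1H)-carboxylate | Cc1cc(OC)c2c(OC(C)C)c(B3OC(C)(C)C(C)(C)O3)cc(-c3c(OC(C)C)cc(OC(C)C)c4c3C[C@@H](C)N(C(=O)OC(C)(C)C)[C@@H]4C)c2c1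
F7 | step 20 | N-Boc penta-O-isopropyl korundamine A (Boc on the tetrahydroisoquinoline nitrogen) | COc1c2c(cc(OC(C)C)c1-c1cc(-c3cc(-c4c(OC(C)C)cc(OC(C)C)c5c4C[C@@H](C)N(C(=O)OC(C)(C)C)[C@@H]5C)c4cc(C)cc(OC)c4c3OC(C)C)c(OC(C)C)c3c(OC)cc(C)cc13)C[C@@H](C)N=C2C
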